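**Retrosynthetic overview** (isochromene locants: C1, O2, C3, C4, C4a, C5, C6, C7, C8, C8a; ring A = pyran, ring B = carbocycle)
1. Mitorubrinic acid ⇒ acid-labile protecting groups off (step 11) ⇒ C7–O ester disconnection to tertiary α-ketol 15 and protected orsellinoyl chloride 19 (step 10).
2. Ring B (C4a–C5–C6–C7–C8–C8a) ⇒ C7–C8 disconnection: an enantioselective carbene-catalysed intramolecular crossed benzoin of the achiral keto-aldehyde 14 closes the ring and sets C7 in one operation.
3. Enabling feature: C7 is a tertiary carbinol carbon flanked by the C6 and C8 ketones (an α-ketol, the benzoin retron); C8 sits on pyran carbon C8a and can be a formyl group, while C6/C7 hang as a 1,2-diketone from the exocyclic push–pull C4a=C5 bond, whose easy rotation lets E and Z isomers of 14 converge.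
4. 14 ⇒ γ-pyrone 8 plus a C4 acetylide: 1,2-addition, then Meyer–Schuster rearrangement (creates C4a=C5 and the C6 ketone) with acetal and ketal hydrolysis.
5. Ring order: orsellinate arene is bought; ring A is closed in step 3 by acylketene/enol ether hetero-Diels–Alder reaction (pyran C2, C4, C5, C6 become C3, C4a, C8a, C1); ring B is closed last, in step 7.

Key step: step 7

Remark on the chemistry: the catalyst enantiomer that delivers (S)-15 in step 7 is identified in a first screen of the two antipodal triazolium salts.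

Step 1
Reactants: 1 2,2,6-trimethyl-4H-1,3-dioxin-4-one
Product: 2 2,2-dimethyl-4-oxo-4H-1,3-dioxine-6-carbaldehyde
Conditions: SeO2 (1.3 equiv), 1,4-dioxane, 95 °C
Reagents that add atoms: selenium dioxide, O=[Se]=O
Why: Riley oxidation, in which selenium dioxide should oxidise the activated 6-methyl group of the vinylogous ester selectively to the aldehyde.

Step 2
Reactants: 2 2,2-dimethyl-4-oxo-4H-1,3-dioxine-6-carbaldehyde; 3 tert-butyl (triphenyl-λ5-phosphanylidene)acetate
Product: 4 tert-butyl (2E)-3-(2,2-dimethyl-4-oxo-4H-1,3-dioxin-6-yl)prop-2-enoate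
Conditions: CH2Cl2, 23 °C
Reagents that add atoms: none
Why: Wittig olefination with a stabilised ylide, which should give the (E)-enoate selectively.

Step 3
Reactants: 4 tert-butyl (2E)-3-(2,2-dimethyl-4-oxo-4H-1,3-dioxin-6-yl)prop-2-enoate; 5 (E)-1,3,3-trimethoxyprop-1-ene
Product: 8 tert-butyl (2E)-3-[5-(dimethoxymethyl)-4-oxo-4H-pyran-2-yl]prop-2-enoate, via acylketene 6 (not isolated), via dihydropyranone 7 (not isolated)
Conditions: 5 (4 equiv), toluene, 110 °C; then DBU (20 mol %), 23 °C
Reagents that add atoms: none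
Why: Thermal retro-[4+2] loss of acetone gives acylketene 6, which should be trapped by the electron-rich enol ether in a hetero-Diels–Alder reaction (ketene carbon bonding to the acetal-bearing carbon), and base-induced β-elimination of methanol from 7 then gives the γ-pyrone that is ring A.

Step 4
Reactants: 9 but-3-yn-2-one
Product: 10 3,3-dimethoxybut-1-yne
Conditions: HC(OMe)3, MeOH, p-TsOH (1 mol %), 23 °C
Reagents that add atoms: trimethyl orthoformate, COC(OC)OC; methanol, CO
Why: Acid-catalysed ketalisation with orthoformate as water scavenger, under which conjugate addition of methanol to the ynone should stay slow.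

Step 5
Reactants: 10 3,3-dimethoxybut-1-yne; 8 tert-butyl (2E)-3-[5-(dimethoxymethyl)-4-oxo-4H-pyran-2-yl]prop-2-enoate
Product: 12 tert-butyl (2E)-3-[4-(3,3-dimethoxybut-1-yn-1-yl)-5-(dimethoxymethyl)-4-hydroxy-4H-pyran-2-yl]prop-2-enoate, via lithium acetylide 11 (not isolated)
Conditions: 10, n-BuLi, THF, −78 °C; LaCl3·2LiCl (30 mol %), then 8, −78 → −40 °C; H2O
Reagents that add atoms: none
Why: 1,2-Addition of a hard alkynyl organometallic to the γ-pyrone carbonyl (the classical entry to 4-substituted pyrylium systems), with the lanthanum salt favouring carbonyl over conjugate addition and the tert-butyl ester resisting attack; the new carbinol centre is racemic and is destroyed in step 6.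

Step 6
Reactants: 12 tert-butyl (2E)-3-[4-(3,3-dimethoxybut-1-yn-1-yl)-5-(dimethoxymethyl)-4-hydroxy-4H-pyran-2-yl]prop-2-enoate
Product: 14 tert-butyl (2E)-3-[4-(2,3-dioxobutylidene)-5-formyl-4H-pyran-2-yl]prop-2-enoate, via keto ketal 13 (not isolated)
Conditions: 2 M aq. HCl, THF, 0 → 40 °C
Reagents that add atoms: water, O
Why: Meyer–Schuster rearrangement, in which acid ionises the pyranol to a 4-alkynylpyrylium ion, water adds at the distal alkyne carbon and tautomerisation gives the pyranylidene ketone (C4a=C5 and C6=O), while acetal and then slower α-keto ketal hydrolysis unmask the formyl group and the 1,2-diketone under aqueous acid that a tert-butyl ester should survive.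

Step 7
Reactants: 14 tert-butyl (2E)-3-[4-(2,3-dioxobutylidene)-5-formyl-4H-pyran-2-yl]prop-2-enoate
Product: 15 tert-butyl (2E)-3-[(7S)-7-hydroxy-7-methyl-6,8-dioxo-7,8-dihydro-6H-isochromen-3-yl]prop-2-enoate
Conditions: cis-2-(pentafluorophenyl)-5a,10b-dihydro-4H,6H-indeno[2,1-b][1,2,4]triazolo[4,3-d][1,4]oxazin-2-ium tetrafluoroborate (10 mol %, the enantiomer that furnishes (S)-15), iPr2NEt (10 mol %), toluene, 23 °C
Reagents that add atoms: none
Why: Deprotonation of the triazolium salt gives a chiral triazolylidene that adds to the C8 formyl group; proton transfer gives the Breslow intermediate (an acyl anion equivalent), which attacks the C7 acetyl carbonyl of the 1,2-diketone, and collapse of the adduct releases the carbene, the C8 ketone and the C7 tertiary alcohol. The closest known reaction type is the enantioselective carbene-catalysed intramolecular crossed aldehyde–ketone benzoin reaction that gives six-membered α-ketols with a fully substituted carbinol carbon. Ring B (C4a, C5, C6, C7, C8, C8a) closes in a 6-exo-trig mode by C7–C8 bond formation. The only stereocentre, C7, is set under catalyst control: the rigid indanyl backbone of the carbene shields one face of the Breslow intermediate so that one enantiotopic face of the C7 ketone is attacked, and the (S) product is targeted by the choice of catalyst enantiomer. The step needs donor/acceptor selectivity (only the aldehyde can form a Breslow intermediate), site selectivity for six-membered closure at C7 over five-membered closure at C6 (C6 is a vinylogous ester carbonyl deactivated by ring oxygen O2, whereas C7 is an acetyl ketone activated by the adjacent carbonyl) and stereoconvergence (the exocyclic C4a=C5 bond is a push–pull alkene with a low rotation barrier, so the E and Z isomers of 14 interconvert and both drain through the isomer whose diketone arm faces the formyl group). A weak amine base and a non-polar solvent should keep carbene addition at C1 and homoenolate pathways reversible or slow.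

Step 8
Reactants: 16 methyl 2,4-dihydroxy-6-methylbenzoate
Product: 17 methyl 2,4-bis(methoxymethoxy)-6-methylbenzoate
Conditions: NaH (2.5 equiv), MOMCl (2.5 equiv), DMF, 0 → 23 °C
Reagents that add atoms: chloromethyl methyl ether, COCCl
Why: Williamson-type O-alkylation of both phenoxides, sodium hydride being needed to engage the hydrogen-bonded 2-hydroxyl.

Step 9
Reactants: 17 methyl 2,4-bis(methoxymethoxy)-6-methylbenzoate
Product: 18 2,4-bis(methoxymethoxy)-6-methylbenzoic acid
Conditions: KOH (10 equiv), MeOH–H2O, 80 °C; then 1 M HCl to pH 4, 0 °C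
Reagents that add atoms: potassium hydroxide, [K+].[OH-]
Why: Saponification of the hindered ester under forcing basic conditions that MOM ethers tolerate, followed by cautious cold acidification.

Step 10
Reactants: 18 2,4-bis(methoxymethoxy)-6-methylbenzoic acid; 15 tert-butyl (2E)-3-[(7S)-7-hydroxy-7-methyl-6,8-dioxo-7,8-dihydro-6H-isochromen-3-yl]prop-2-enoate
Product: 20 (7S)-3-[(1E)-3-tert-butoxy-3-oxoprop-1-en-1-yl]-7-methyl-6,8-dioxo-7,8-dihydro-6H-isochromen-7-yl 2,4-bis(methoxymethoxy)-6-methylbenzoate, via acid chloride 19 (not isolated)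
Conditions: 18, 1-chloro-N,N,2-trimethylprop-1-en-1-amine, CH2Cl2, 0 °C; then 15, Et3N, DMAP (20 mol %), CH2Cl2, 0 → 23 °C
Reagents that add atoms: none
Why: Neutral acid chloride formation with Ghosez's reagent (no HCl, so the MOM ethers survive) followed by DMAP-catalysed acylation of the tertiary α-ketol hydroxyl, in which C7 is not touched and so keeps its configuration, while low temperature and short exposure to amine limit base-induced α-ketol rearrangement.

Step 11
Reactants: 20 (7S)-3-[(1E)-3-tert-butoxy-3-oxoprop-1-en-1-yl]-7-methyl-6,8-dioxo-7,8-dihydro-6H-isochromen-7-yl 2,4-bis(methoxymethoxy)-6-methylbenzoate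
Product: 21 (S)-mitorubrinic acid
Conditions: TFA–CH2Cl2–H2O (30:65:5), 0 → 23 °C
Reagents that add atoms: none
Why: Acidolysis, in which TFA should cleave the tert-butyl ester (loss of isobutene) and both aryl MOM acetals in one operation, while the azaphilone core and the tertiary benzoate, whose ionisation at C7 is disfavoured by the two flanking ketones, should be stable to acid.

**Compound list**
1 | 2,2,6-trimethyl-4H-1,3-dioxin-4-one | CC1=CC(=O)OC(C)(C)O1 | starting material
2 | 2,2-dimethyl-4-oxo-4H-1,3-dioxine-6-carbaldehyde | CC1(C)OC(=O)C=C(C=O)O1 | intermediate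
3 | tert-butyl (triphenyl-λ5-phosphanylidene)acetate | CC(C)(C)OC(=O)C=P(c1ccccc1)(c1ccccc1)c1ccccc1 | starting material
4 | tert-butyl (2E)-3-(2,2-dimethyl-4-oxo-4H-1,3-dioxin-6-yl)prop-2-enoate | CC1(C)OC(=O)C=C(/C=C/C(=O)OC(C)(C)C)O1 | intermediate
5 | (E)-1,3,3-trimethoxyprop-1-ene | CO/C=C/C(OC)OC | starting material
6 | tert-butyl (2E)-4,6-dioxohexa-2,5-dienoate (acylketene, not isolated) | O=C=CC(=O)/C=C/C(=O)OC(C)(C)C | intermediate
7 | tert-butyl (2E)-3-[5-(dimethoxymethyl)-6-methoxy-4-oxo-5,6-dihydro-4H-pyran-2-yl]prop-2-enoate (diastereomer mixture, not isolated) | COC(OC)C1C(OC)OC(/C=C/C(=O)OC(C)(C)C)=CC1=O | intermediate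
8 | tert-butyl (2E)-3-[5-(dimethoxymethyl)-4-oxo-4H-pyran-2-yl]prop-2-enoate | COC(OC)C1=COC(/C=C/C(=O)OC(C)(C)C)=CC1=O | intermediate
9 | but-3-yn-2-one | CC(=O)C#C | starting material
10 | 3,3-dimethoxybut-1-yne | COC(C)(OC)C#C | intermediate
11 | lithium 3,3-dimethoxybut-1-yn-1-ide (not isolated) | [Li]C#CC(C)(OC)OC | intermediate
12 | tert-butyl (2E)-3-[4-(3,3-dimethoxybut-1-yn-1-yl)-5-(dimethoxymethyl)-4-hydroxy-4H-pyran-2-yl]prop-2-enoate (racemic) | COC(OC)C1=COC(/C=C/C(=O)OC(C)(C)C)=CC1(O)C#CC(C)(OC)OC | intermediate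
13 | tert-butyl (2E)-3-[4-(3,3-dimethoxy-2-oxobutylidene)-5-formyl-4H-pyran-2-yl]prop-2-enoate (not isolated) | COC(C)(OC)C(=O)C=C1C=C(/C=C/C(=O)OC(C)(C)C)OC=C1C=O | intermediate
14 | tert-butyl (2E)-3-[4-(2,3-dioxobutylidene)-5-formyl-4H-pyran-2-yl]prop-2-enoate (E/Z mixture at the exocyclic bond) | CC(=O)C(=O)C=C1C=C(/C=C/C(=O)OC(C)(C)C)OC=C1C=O | intermediate
15 | tert-butyl (2E)-3-[(7S)-7-hydroxy-7-methyl-6,8-dioxo-7,8-dihydro-6H-isochromen-3-yl]prop-2-enoate | O[C@@]1(C)C(=O)C=C2C=C(/C=C/C(=O)OC(C)(C)C)OC=C2C1=O | intermediate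
16 | methyl 2,4-dihydroxy-6-methylbenzoate (methyl orsellinate) | COC(=O)c1c(C)cc(O)cc1O | starting material
17 | methyl 2,4-bis(methoxymethoxy)-6-methylbenzoate | COCOc1cc(C)c(C(=O)OC)c(OCOC)c1 | intermediate
18 | 2,4-bis(methoxymethoxy)-6-methylbenzoic acid | COCOc1cc(C)c(C(=O)O)c(OCOC)c1 | intermediate
19 | 2,4-bis(methoxymethoxy)-6-methylbenzoyl chloride (not isolated) | COCOc1cc(C)c(C(Cl)=O)c(OCOC)c1 | intermediate
20 | (7S)-3-[(1E)-3-tert-butoxy-3-oxoprop-1-en-1-yl]-7-methyl-6,8-dioxo-7,8-dihydro-6H-isochromen-7-yl 2,4-bis(methoxymethoxy)-6-methylbenzoate | Cc1cc(OCOC)cc(OCOC)c1C(=O)O[C@@]1(C)C(=O)C=C2C=C(/C=C/C(=O)OC(C)(C)C)OC=C2C1=O | intermediate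
21 | (S)-mitorubrinic acid | Cc1cc(O)cc(O)c1C(=O)O[C@@]1(C)C(=O)C=C2C=C(/C=C/C(=O)O)OC=C2C1=O | target

**Step count**
Total steps: 11. Longest linear sequence: 8 steps (steps 1, 2, 3, 5, 6, 7, 10, 11); step 4 and steps 8–9 are side branches.

**Steps most likely to fail**

Step 7. Carbene addition at the electrophilic C1 position of the pyranylidene, homoenolate chemistry of the β-oxy enal, or poor facial selectivity could erode conversion or enantiopurity. The fallback makes the same C7–C8 bond by an aldol–oxidation sequence and sets out from pyranone 8. Commercial racemic tert-butyl(but-3-yn-2-yloxy)dimethylsilane is deprotonated with n-BuLi to the lithium silyloxybutynide F1, which is added to 8 as in step 5 to give the silyloxy pyranol F2. Dilute acid (pyridinium p-toluenesulfonate, wet acetone) effects Meyer–Schuster rearrangement and acetal hydrolysis to the α-silyloxy ketone aldehyde F3. LiN(SiMe3)2 in THF at −78 °C enolises the only enolisable position (C7), and a 6-(enolexo)-exo-trig aldol addition to the formyl group gives the β-hydroxy ketone F4. Dess–Martin periodinane oxidises the C8 carbinol to the silyl-protected dione F5, and HF·pyridine removes the silyl group to give the racemic ketol F6. The enantiomers are separated by preparative HPLC on a chiral stationary phase; the (S) enantiomer is 15, where the fallback rejoins the route.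

Step 5. Conjugate addition at the unsubstituted C6 position of the pyrone, followed by ring opening, could compete with carbonyl addition. The fallback forms the C4a=C5 bond by an Eschenmoser sulfide contraction instead of an organometallic addition and sets out from 8. Lawesson's reagent (toluene, 80 °C) gives the pyranthione F7. Commercial 3,3-dimethoxybutan-2-one is brominated with phenyltrimethylammonium tribromide in THF to the bromoketone F8, which S-alkylates F7 in acetonitrile to the 4-(alkylthio)pyrylium bromide F9. Et3N and PPh3 then bring about thiirane formation and sulfur extrusion to the pyranylidene ketone bis-acetal F10. Hydrolysis under the conditions of step 6 returns to the route at 14.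

Step 6. The slow α-keto ketal hydrolysis could cost the tert-butyl ester or decompose the polycarbonyl product. The fallback unmasks the 1,2-diketone by oxidation instead of hydrolysis and sets out from 8. But-3-yn-2-ol is doubly deprotonated with n-BuLi (2 equiv) to the dilithium butynolate F11, which adds to 8 to give the diol F12. Mild acid (pyridinium p-toluenesulfonate, wet acetone) gives the α-hydroxy ketone aldehyde F13 by Meyer–Schuster rearrangement and acetal hydrolysis. Dess–Martin periodinane oxidises the secondary alcohol, and the fallback returns to the route at 14.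

**Further compounds**
F1 | step 7 | lithium 3-[(tert-butyldimethylsilyl)oxy]but-1-yn-1-ide | [Li]C#CC(C)O[Si](C)(C)C(C)(C)C
F2 | step 7 | tert-butyl (2E)-3-[4-{3-[(tert-butyldimethylsilyl)oxy]but-1-yn-1-yl}-5-(dimethoxymethyl)-4-hydroxy-4H-pyran-2-yl]prop-2-enoate | COC(OC)C1=COC(/C=C/C(=O)OC(C)(C)C)=CC1(O)C#CC(C)O[Si](C)(C)C(C)(C)C
F3 | step 7 | tert-butyl (2E)-3-[4-{3-[(tert-butyldimethylsilyl)oxy]-2-oxobutylidene}-5-formyl-4H-pyran-2-yl]prop-2-enoate | CC(O[Si](C)(C)C(C)(C)C)C(=O)C=C1C=C(/C=C/C(=O)OC(C)(C)C)OC=C1C=O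
F4 | step 7 | tert-butyl (2E)-3-{7-[(tert-butyldimethylsilyl)oxy]-8-hydroxy-7-methyl-6-oxo-7,8-dihydro-6H-isochromen-3-yl}prop-2-enoate | CC1(O[Si](C)(C)C(C)(C)C)C(=O)C=C2C=C(/C=C/C(=O)OC(C)(C)C)OC=C2C1O
F5 | step 7 | tert-butyl (2E)-3-{7-[(tert-butyldimethylsilyl)oxy]-7-methyl-6,8-dioxo-7,8-dihydro-6H-isochromen-3-yl}prop-2-enoate (racemic) | CC1(O[Si](C)(C)C(C)(C)C)C(=O)C=C2C=C(/C=C/C(=O)OC(C)(C)C)OC=C2C1=O
F6 | step 7 | tert-butyl (2E)-3-(7-hydroxy-7-methyl-6,8-dioxo-7,8-dihydro-6H-isochromen-3-yl)prop-2-enoate (racemic) | CC1(O)C(=O)C=C2C=C(/C=C/C(=O)OC(C)(C)C)OC=C2C1=O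
F7 | step 5 | tert-butyl (2E)-3-[5-(dimethoxymethyl)-4-sulfanylidene-4H-pyran-2-yl]prop-2-enoate | COC(OC)C1=COC(/C=C/C(=O)OC(C)(C)C)=CC1=S
F8 | step 5 | 1-bromo-3,3-dimethoxybutan-2-one | COC(C)(OC)C(=O)CBr
F9 | step 5 | 2-[(1E)-3-tert-butoxy-3-oxoprop-1-en-1-yl]-4-[(3,3-dimethoxy-2-oxobutyl)sulfanyl]-5-(dimethoxymethyl)pyrylium bromide | COC(OC)c1c[o+]c(/C=C/C(=O)OC(C)(C)C)cc1SCC(=O)C(C)(OC)OC.[Br-]
F10 | step 5 | tert-butyl (2E)-3-[4-(3,3-dimethoxy-2-oxobutylidene)-5-(dimethoxymethyl)-4H-pyran-2-yl]prop-2-enoate | COC(C)(OC)C(=O)C=C1C=C(/C=C/C(=O)OC(C)(C)C)OC=C1C(OC)OC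
F11 | step 6 | dilithium salt of but-3-yn-2-ol | [Li]C#CC(C)O[Li]
F12 | step 6 | tert-butyl (2E)-3-[5-(dimethoxymethyl)-4-hydroxy-4-(3-hydroxybut-1-yn-1-yl)-4H-pyran-2-yl]prop-2-enoate | COC(OC)C1=COC(/C=C/C(=O)OC(C)(C)C)=CC1(O)C#CC(C)O
F13 | step 6 | tert-butyl (2E)-3-[5-formyl-4-(3-hydroxy-2-oxobutylidene)-4H-pyran-2-yl]prop-2-enoate | CC(O)C(=O)C=C1C=C(/C=C/C(=O)OC(C)(C)C)OC=C1C=O
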